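The readings come from a simulation with constants of no real substance, noise included.

The larch and elm readings cannot lie on one curve against clock time: at 0.667 h larch still holds 53% of its electrophile and elm 27%. The two runs differ in the nucleophile charge.

| setting | larch | elm | noon | dawn |
|---|---|---|---|---|
| electrophile | 0.25 M | 0.25 M | 0.25 M | 0.25 M |
| nucleophile | 2.8 equiv | 5.9 equiv | 2.00 equiv | 4.00 equiv |
| scavenger | 1 equiv | 1 equiv | 1.00 equiv | 1.00 equiv |
| gas | 150 mM (held) | 150 mM (held) | 150 mM (held) | 150 mM (held) |
| remark | run made earlier | run made earlier |  |  |
| time |  |  | 2.5 h | 2.5 h |

| run | time / h | electrophile / % | product / % |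
|---|---|---|---|
| larch | 0.667 | 53 | 45 |
| larch | 1.33 | 31 | 70 |
| larch | 2.00 | 20 | 73 |
| larch | 2.50 | 17 | 79 |
| elm | 0.667 | 27 | 72 |
| elm | 1.33 | 9 | 92 |
| elm | 2.00 | 3 | 97 |
| elm | 2.50 | 3 | 99 |

(scatter of a reading: 1.5 percentage points)

- the numbers in the tables scatter with a standard deviation of 1.5 percentage points
- at the start none of the gas is in solution
- what has gone from electrophile into another species counts as reacted, even if it can come back

- part of the electrophile that has reacted at the end, noon
- part of the electrophile that has reacted at the end, dawn
- what raising the equivalents of nucleophile from its lowest to its highest value here does to the part of the electrophile that has reacted (changes below 5 percentage points count as none) (it rises / it falls / no change)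

We take the electrophile as limiting reagent and let each one consume one nucleophile. With r the equivalents of nucleophile, x the part reacted and t the time, (r − x)/(r(1 − x)) then grows as exp(t/τ). Here τ, the excess time, is one over κ times the excess equivalents of nucleophile, and κ is the rate constant times the electrophile's starting concentration.

So two times compare: τ and the time of the flask. The last larch reading gives κ = 0.316 h⁻¹. The first gives 0.376 h⁻¹, which is higher, so κ read this way is lower at the last larch reading than at the first. We keep the last reading, which stands at the asked time.

Noon then has τ = 3.17 h, longer than its 2.5 h, and we expect 70.6%. Dawn has τ = 1.06 h, shorter than its run, and we expect 92.8%.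

The forecast, which holds that “the reaction looks first order in nucleophile”, gives 72% for noon and 94% for dawn, slightly above ours, and says it rises.

The flasks give 71.2% in noon and 93.1% in dawn. As to the part reacted when the nucleophile goes from noon's charge to dawn's, it rises, by 22 percentage points.

    acid set free + scavenger → scavenged by-product (k = 0.320 L mol⁻¹ min⁻¹)
    electrophile + nucleophile → acid set free + product (k = 0.0270 L mol⁻¹ min⁻¹)
    electrophile + acid set free ⇌ idle adduct, settled at all times (K = 24.0 L mol⁻¹)
    gas ⇌ free base, rate k4*(csat - [free base]) (kL = 0.520 min⁻¹)
    acid set free + free base ⇌ salt of the base (K = 8.50 L mol⁻¹, k = 2.70 L mol⁻¹ min⁻¹)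
    nucleophile + acid set free ⇌ protonated nucleophile, settled at all times (K = 120 L mol⁻¹)

In noon at 2.50 h, free nucleophile stands at 42.2% of its charge, with 0.119 M held as protonated nucleophile. The neighbour flask is noon with 3.40 equiv of nucleophile. With the same κ its τ is 1.32 h, shorter than the run, and the reckoning gives 88.9%. The neighbour flask gives 89.0% reacted, with 88.1% as product.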